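**Plan**

- Retrosynthesis: first the exocyclic C–butanoyl bond of the dearomatised ring (ring B) and the O-protecting groups are removed. Then two ring-B bonds are cut in one operation, carbonyl carbon to benzyl-bearing carbon and oxygenated carbon to quaternary carbon. This gives a two-carbon ynol ether that carries the whole acylphloroglucinol arm (ring A) and a four-carbon 3-ethoxycyclobutenone. Last come the benzyl–alkyne bond and the cyclobutenone (ketene plus ethoxyethyne).
- Feature used: ring B is a 3,5-dioxygenated cyclohexa-2,5-dien-1-one whose C4 carries two carbon groups. It is therefore the [4+2] adduct of a vinylketene (C1=C6–C5=C4) and an alkyne (C2≡C3), it cannot aromatise, and the vinylketene can be stored as a cyclobutenone whose sp3 carbon is C4.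
- Forward: ring A is bought as 5-methoxyresorcinol and elaborated to the ynol ether (steps 1–5). The cyclobutenone is made and resolved (steps 6–8). Ring B is formed in step 9, and enol ether hydrolysis, C-butanoylation and desilylation finish the route (steps 10–12).
- Stereochemistry: the only stereocentre (C4 of ring B) is fixed in the cyclobutenone by resolution and should be carried into ring B with retention, because the metal never releases that carbon.

Key step: step 9

Remark on the chemistry: ring B is a rapidly tautomerising enolised triketone, so every ring-B compound is written in the enol form that matches the target SMILES; the descriptor at the quaternary carbon (4S or 4R) changes along the route only because substituent priorities change, not the spatial arrangement.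

**Route**

Step 1
Reactants: 1 5-methoxybenzene-1,3-diol; 2 hexanenitrile
Product: 4 1-(2,4-dihydroxy-6-methoxyphenyl)hexan-1-one, via ketiminium chloride 3 (not isolated)
Conditions: HCl (gas), ZnCl2 (0.2 equiv), Et2O, 0 °C; then H2O, 100 °C
Reagents that add atoms: water (O)
Why: Hoesch reaction (acylation of a phloroglucinol-type arene by a nitrile, then hydrolysis of the ketiminium salt); the two equivalent positions between OH and OMe should be favoured over the single position between the hydroxyls, and the minor symmetric isomer is removed by crystallisation or chromatography.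

Step 2
Reactants: 4 1-(2,4-dihydroxy-6-methoxyphenyl)hexan-1-one
Product: 5 1-{3-[(dimethylamino)methyl]-2,4-dihydroxy-6-methoxyphenyl}hexan-1-one
Conditions: Me2NH (40% aq.), CH2O (37% aq.), EtOH, 0 °C to rt
Reagents that add atoms: formaldehyde (C=O); dimethylamine (CNC)
Why: Mannich reaction of a phenol; the iminium ion should attack the ring carbon flanked by the two free hydroxyls (hydrogen-bond delivery from both sides), which is the carbon that becomes the methylene bridge.

Step 3
Reactants: 5 1-{3-[(dimethylamino)methyl]-2,4-dihydroxy-6-methoxyphenyl}hexan-1-one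
Product: 7 1-{2,4-bis[(tert-butyldimethylsilyl)oxy]-3-[(dimethylamino)methyl]-6-methoxyphenyl}hexan-1-one, via disodium bisphenoxide 6 (not isolated)
Conditions: NaH (2.2 equiv), THF/DMF, 0 °C; then TBSCl (2.3 equiv), rt
Reagents that add atoms: tert-butyldimethylsilyl chloride (CC(C)(C)[Si](C)(C)Cl)
Why: O-silylation of phenoxides; both phenols must be masked because a free ortho-hydroxyl would add to the ynol ether made in step 5 and would quench the nickel catalyst in step 9.

Step 4
Reactants: 7 1-{2,4-bis[(tert-butyldimethylsilyl)oxy]-3-[(dimethylamino)methyl]-6-methoxyphenyl}hexan-1-one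
Product: 8 1-{2,4-bis[(tert-butyldimethylsilyl)oxy]-3-(chloromethyl)-6-methoxyphenyl}hexan-1-one
Conditions: ClCO2Et (1.2 equiv), CH2Cl2, 0 °C to rt
Reagents that add atoms: ethyl chloroformate (CCOC(=O)Cl)
Why: chloroformate dealkylation of a tertiary benzylic amine (von Braun-type); N-acylation gives an acylammonium ion from which chloride should displace the electron-rich benzyl group in preference to methyl.

Step 5
Reactants: 8 1-{2,4-bis[(tert-butyldimethylsilyl)oxy]-3-(chloromethyl)-6-methoxyphenyl}hexan-1-one; 9 ethoxyethyne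
Product: 11 1-{2,4-bis[(tert-butyldimethylsilyl)oxy]-3-(3-ethoxyprop-2-yn-1-yl)-6-methoxyphenyl}hexan-1-one, via lithium ethoxyacetylide 10 (not isolated)
Conditions: 9 (2.5 equiv), n-BuLi (2.4 equiv), THF, −78 °C; then 8, DMPU, LiI (cat.), −78 to 0 °C
Reagents that add atoms: none
Why: SN2 alkylation of a lithium alkoxyacetylide by a benzylic halide; the ketone, twisted out of conjugation between two ortho substituents, should at most be enolised reversibly by the excess acetylide and not attacked.

Step 6
Reactants: 12 propanoic acid; 13 1-bromo-3-methylbut-2-ene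
Product: 15 rac-2,5-dimethylhex-4-enoic acid, via dilithium enediolate 14 (not isolated)
Conditions: LiN(iPr)2 (2.2 equiv), THF, 0 °C; then 13, 0 °C to rt; aq. HCl work-up
Reagents that add atoms: none
Why: alkylation of a carboxylic acid dianion; the primary allylic bromide should react at carbon by SN2, and the stereocentre formed is racemic and is erased in step 7.

Step 7
Reactants: 15 rac-2,5-dimethylhex-4-enoic acid; 9 ethoxyethyne
Product: 18 rac-3-ethoxy-4-methyl-4-(3-methylbut-2-en-1-yl)cyclobut-2-en-1-one, via acid chloride 16 (not isolated), via methyl(prenyl)ketene 17 (not isolated)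
Conditions: (COCl)2 (1.2 equiv), CH2Cl2, 0 °C to rt, evaporate; then 9 (2 equiv), Et3N (1.5 equiv), MeCN, 50 °C
Reagents that add atoms: none
Why: dehydrochlorination to the disubstituted ketene followed by ketene–ynol ether [2+2] cycloaddition; the nucleophilic terminal carbon of the ynol ether bonds to the ketene carbonyl carbon, so the ethoxy group ends at C3 and the methyl/prenyl carbon at C4, and the quaternary centre is formed racemic.

Step 8
Reactants: 18 rac-3-ethoxy-4-methyl-4-(3-methylbut-2-en-1-yl)cyclobut-2-en-1-one
Product: 19 (4S)-3-ethoxy-4-methyl-4-(3-methylbut-2-en-1-yl)cyclobut-2-en-1-one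
Conditions: preparative SFC, amylose tris(3,5-dimethylphenylcarbamate) stationary phase, CO2/iPrOH, 35 °C
Reagents that add atoms: none
Why: resolution of enantiomers by chromatography on a chiral stationary phase (no bond is made), which fixes the configuration of the quaternary carbon; the unwanted enantiomer can be returned to the racemate through the achiral, tautomerising 3-hydroxycyclobutenone.

Step 9
Reactants: 19 (4S)-3-ethoxy-4-methyl-4-(3-methylbut-2-en-1-yl)cyclobut-2-en-1-one; 11 1-{2,4-bis[(tert-butyldimethylsilyl)oxy]-3-(3-ethoxyprop-2-yn-1-yl)-6-methoxyphenyl}hexan-1-one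
Product: 20 (4S)-2-({2,6-bis[(tert-butyldimethylsilyl)oxy]-3-hexanoyl-4-methoxyphenyl}methyl)-3,5-diethoxy-4-methyl-4-(3-methylbut-2-en-1-yl)cyclohexa-2,5-dien-1-one
Conditions: Ni(cod)2 (10 mol%), PPh3 (20 mol%), toluene, 0 °C to rt
Reagents that add atoms: none
Why: Proposed new method: zerovalent nickel should add oxidatively into the strained acyl–C4 (quaternary sp3) bond of 19 to give a nickelacyclopentenone (equivalently an η4-vinylketene complex with nickel held on one face), the ynol ether 11 then inserts so that its nucleophilic benzyl-bearing carbon joins the electrophilic acyl carbon while its ethoxy-bearing carbon stays on nickel, and C–C reductive elimination joins that carbon to C4. The closest known reaction type is the nickel-catalysed [4+2] synthesis of phenols from cyclobutenones and alkynes, which makes the same two bonds; new here are a 4,4-disubstituted cyclobutenone (so the product must stop at the cyclohexa-2,5-dienone), an ynol ether as the alkyne, and the transfer of a stereocentre. Ring B is closed in a formal [4+2] mode by insertion of the two alkyne carbons into the acyl–C4 bond, the last bond arising by C(sp2)–C(sp3) reductive elimination from a seven-membered nickelacycle. No stereocentre is created: C4 stays bound to nickel from oxidative addition to reductive elimination, both of which proceed with retention, so the configuration of 19 should pass into 20 unchanged. The step needs regioselectivity (secured by the polarisation of the ynol ether and by placing the small ethoxy-bearing carbon next to the quaternary centre), chemoselectivity (the di-ortho-substituted aryl ketone, the silyl ethers and the trisubstituted alkene offer the metal no competing strained or activated bond) and stereochemical fidelity (secured by working at or below room temperature, where thermal ring opening of 19 to the free, achiral vinylketene does not occur).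

Step 10
Reactants: 20 (4S)-2-({2,6-bis[(tert-butyldimethylsilyl)oxy]-3-hexanoyl-4-methoxyphenyl}methyl)-3,5-diethoxy-4-methyl-4-(3-methylbut-2-en-1-yl)cyclohexa-2,5-dien-1-one
Product: 21 (4S)-2-({2,6-bis[(tert-butyldimethylsilyl)oxy]-3-hexanoyl-4-methoxyphenyl}methyl)-3,5-dihydroxy-4-methyl-4-(3-methylbut-2-en-1-yl)cyclohexa-2,5-dien-1-one
Conditions: 1 M aq. HCl, THF, rt
Reagents that add atoms: water (O)
Why: acid-catalysed hydrolysis of two vinylogous esters (conjugate addition of water, loss of ethanol), driven by formation of the enolised triketone; aryl silyl ethers and the trisubstituted alkene should tolerate dilute acid at room temperature, and the quaternary centre cannot epimerise.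

Step 11
Reactants: 21 (4S)-2-({2,6-bis[(tert-butyldimethylsilyl)oxy]-3-hexanoyl-4-methoxyphenyl}methyl)-3,5-dihydroxy-4-methyl-4-(3-methylbut-2-en-1-yl)cyclohexa-2,5-dien-1-one; 22 butanoic acid
Product: 24 (4R)-2-butanoyl-6-({2,6-bis[(tert-butyldimethylsilyl)oxy]-3-hexanoyl-4-methoxyphenyl}methyl)-3,5-dihydroxy-4-methyl-4-(3-methylbut-2-en-1-yl)cyclohexa-2,5-dien-1-one, via enol butanoate 23 (not isolated)
Conditions: DCC (1.2 equiv), DMAP (0.3 equiv), CH2Cl2, 0 °C to rt
Reagents that add atoms: none
Why: carbodiimide O-acylation of the acidic enol followed by DMAP-mediated O-to-C acyl transfer (Fries-type rearrangement of an enol ester of a cyclic 1,3-dione) to the only ring-B carbon that still bears hydrogen; the chelated β-triketone is the thermodynamic sink and ring A has no free hydroxyl.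

Step 12
Reactants: 24 (4R)-2-butanoyl-6-({2,6-bis[(tert-butyldimethylsilyl)oxy]-3-hexanoyl-4-methoxyphenyl}methyl)-3,5-dihydroxy-4-methyl-4-(3-methylbut-2-en-1-yl)cyclohexa-2,5-dien-1-one
Product: 25 (4R)-2-butanoyl-6-[(3-hexanoyl-2,6-dihydroxy-4-methoxyphenyl)methyl]-3,5-dihydroxy-4-methyl-4-(3-methylbut-2-en-1-yl)cyclohexa-2,5-dien-1-one
Conditions: Bu4NF (2.5 equiv), AcOH (3 equiv), THF, 0 °C
Reagents that add atoms: none
Why: fluoride-induced cleavage of aryl silyl ethers; buffering with acetic acid keeps the medium near neutral, so the β-triketone, the prenyl group and the quaternary stereocentre should be untouched.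

**Compound list**

1 | 5-methoxybenzene-1,3-diol | COc1cc(O)cc(O)c1 | starting material
2 | hexanenitrile | CCCCCC#N | starting material
3 | 1-(2,4-dihydroxy-6-methoxyphenyl)hexan-1-iminium chloride | CCCCCC(=[NH2+])c1c(OC)cc(O)cc1O.[Cl-] | intermediate
4 | 1-(2,4-dihydroxy-6-methoxyphenyl)hexan-1-one | CCCCCC(=O)c1c(OC)cc(O)cc1O | intermediate
5 | 1-{3-[(dimethylamino)methyl]-2,4-dihydroxy-6-methoxyphenyl}hexan-1-one | CCCCCC(=O)c1c(OC)cc(O)c(CN(C)C)c1O | intermediate
6 | disodium bisphenoxide of 5 | CCCCCC(=O)c1c(OC)cc([O-])c(CN(C)C)c1[O-].[Na+].[Na+] | intermediate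
7 | 1-{2,4-bis[(tert-butyldimethylsilyl)oxy]-3-[(dimethylamino)methyl]-6-methoxyphenyl}hexan-1-one | CCCCCC(=O)c1c(OC)cc(O[Si](C)(C)C(C)(C)C)c(CN(C)C)c1O[Si](C)(C)C(C)(C)C | intermediate
8 | 1-{2,4-bis[(tert-butyldimethylsilyl)oxy]-3-(chloromethyl)-6-methoxyphenyl}hexan-1-one | CCCCCC(=O)c1c(OC)cc(O[Si](C)(C)C(C)(C)C)c(CCl)c1O[Si](C)(C)C(C)(C)C | intermediate
9 | ethoxyethyne | CCOC#C | starting material
10 | lithium ethoxyacetylide | CCOC#[C-].[Li+] | intermediate
11 | 1-{2,4-bis[(tert-butyldimethylsilyl)oxy]-3-(3-ethoxyprop-2-yn-1-yl)-6-methoxyphenyl}hexan-1-one | CCCCCC(=O)c1c(OC)cc(O[Si](C)(C)C(C)(C)C)c(CC#COCC)c1O[Si](C)(C)C(C)(C)C | intermediate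
12 | propanoic acid | CCC(=O)O | starting material
13 | 1-bromo-3-methylbut-2-ene | CC(C)=CCBr | starting material
14 | dilithium enediolate of propanoic acid | CC=C([O-])[O-].[Li+].[Li+] | intermediate
15 | rac-2,5-dimethylhex-4-enoic acid | CC(CC=C(C)C)C(=O)O | intermediate
16 | rac-2,5-dimethylhex-4-enoyl chloride | CC(CC=C(C)C)C(=O)Cl | intermediate
17 | 2,5-dimethylhexa-1,4-dien-1-one (methyl(prenyl)ketene) | CC(CC=C(C)C)=C=O | intermediate
18 | rac-3-ethoxy-4-methyl-4-(3-methylbut-2-en-1-yl)cyclobut-2-en-1-one | CCOC1=CC(=O)C1(C)CC=C(C)C | intermediate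
19 | (4S)-3-ethoxy-4-methyl-4-(3-methylbut-2-en-1-yl)cyclobut-2-en-1-one | CCOC1=CC(=O)[C@@]1(C)CC=C(C)C | intermediate
20 | (4S)-2-({2,6-bis[(tert-butyldimethylsilyl)oxy]-3-hexanoyl-4-methoxyphenyl}methyl)-3,5-diethoxy-4-methyl-4-(3-methylbut-2-en-1-yl)cyclohexa-2,5-dien-1-one | CCCCCC(=O)c1c(OC)cc(O[Si](C)(C)C(C)(C)C)c(CC2=C(OCC)[C@@](C)(CC=C(C)C)C(OCC)=CC2=O)c1O[Si](C)(C)C(C)(C)C | intermediate
21 | (4S)-2-({2,6-bis[(tert-butyldimethylsilyl)oxy]-3-hexanoyl-4-methoxyphenyl}methyl)-3,5-dihydroxy-4-methyl-4-(3-methylbut-2-en-1-yl)cyclohexa-2,5-dien-1-one | CCCCCC(=O)c1c(OC)cc(O[Si](C)(C)C(C)(C)C)c(CC2=C(O)[C@@](C)(CC=C(C)C)C(O)=CC2=O)c1O[Si](C)(C)C(C)(C)C | intermediate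
22 | butanoic acid | CCCC(=O)O | starting material
23 | enol butanoate of 21 (butanoyl on the enol oxygen next to the ring CH) | CCCCCC(=O)c1c(OC)cc(O[Si](C)(C)C(C)(C)C)c(CC2=C(O)[C@@](C)(CC=C(C)C)C(OC(=O)CCC)=CC2=O)c1O[Si](C)(C)C(C)(C)C | intermediate
24 | (4R)-2-butanoyl-6-({2,6-bis[(tert-butyldimethylsilyl)oxy]-3-hexanoyl-4-methoxyphenyl}methyl)-3,5-dihydroxy-4-methyl-4-(3-methylbut-2-en-1-yl)cyclohexa-2,5-dien-1-one | CCCCCC(=O)c1c(OC)cc(O[Si](C)(C)C(C)(C)C)c(CC2=C(O)[C@@](C)(CC=C(C)C)C(O)=C(C(=O)CCC)C2=O)c1O[Si](C)(C)C(C)(C)C | intermediate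
25 | (4R)-2-butanoyl-6-[(3-hexanoyl-2,6-dihydroxy-4-methoxyphenyl)methyl]-3,5-dihydroxy-4-methyl-4-(3-methylbut-2-en-1-yl)cyclohexa-2,5-dien-1-one | CCCCCC(=O)c1c(OC)cc(O)c(CC2=C(O)[C@@](C)(CC=C(C)C)C(O)=C(C(=O)CCC)C2=O)c1O | target

**Step count and risks**

Total steps: 12. Longest linear sequence: 9 steps (steps 1–5, then 9–12).

First, step 9 (Proposed new method). The metal may fail to enter the hindered acyl–quaternary carbon bond, the ynol ether may oligomerise on nickel, β-hydride loss from the nickel-bound carbon may intervene, or the metal may release the vinylketene so that configuration is lost. The fallback uses known chemistry and sets out from racemic 18 and 11 without nickel. Heating in toluene at 110 °C (or irradiation at room temperature) should trigger the Danheiser-type sequence: 4π ring opening to the vinylketene, [2+2] addition of the ynol ether, a second 4π opening and 6π closure. This should give the linearly conjugated dienone rac-2-({2,6-bis[(tert-butyldimethylsilyl)oxy]-3-hexanoyl-4-methoxyphenyl}methyl)-3,5-diethoxy-6-methyl-6-(3-methylbut-2-en-1-yl)cyclohexa-2,4-dien-1-one F1, a different bis-enol ether of the same ring. Hydrolysis under the conditions of step 10 should give the racemic trione rac-2-({2,6-bis[(tert-butyldimethylsilyl)oxy]-3-hexanoyl-4-methoxyphenyl}methyl)-3,5-dihydroxy-4-methyl-4-(3-methylbut-2-en-1-yl)cyclohexa-2,5-dien-1-one F2. Chromatography on the chiral phase of step 8 then delivers 21, where the route is rejoined.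

Second, step 5. Substitution at the di-ortho-substituted benzylic carbon may be slow, the acetylide may add to or enolise the ketone, and base may isomerise the propargyl arene to an allene. The fallback sets out from 5. Methyl iodide in acetone should give the ammonium salt [(3-hexanoyl-2,6-dihydroxy-4-methoxyphenyl)methyl]trimethylammonium iodide F3. Adding F3 to excess lithium ethoxyacetylide 10 (THF, −78 to 0 °C) should make the ortho-phenoxide expel trimethylamine and the acetylide add to the exocyclic methylene, an elimination–addition sequence known for phenolic Mannich bases in which the ketone is protected as a vinylogous carboxylate. This gives the dilithium bisphenoxide of 1-[3-(3-ethoxyprop-2-yn-1-yl)-2,4-dihydroxy-6-methoxyphenyl]hexan-1-one F4, which is silylated in the same flask with TBSCl and comes back to the route at 11.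

Third, step 10. The aryl silyl ethers may be partly lost under the acidic hydrolysis, or acid may cyclise the prenyl group onto a neighbouring enol oxygen. The fallback sets out from 20 and changes the end game. Aqueous LiOH in THF/MeOH at 50 °C should hydrolyse both vinylogous esters by addition–elimination and remove both silyl groups, giving (4S)-2-[(3-hexanoyl-2,6-dihydroxy-4-methoxyphenyl)methyl]-3,5-dihydroxy-4-methyl-4-(3-methylbut-2-en-1-yl)cyclohexa-2,5-dien-1-one F5. Excess butanoyl chloride with Et3N and DMAP should acylate the phenols and, through the enol ester, the ring-B carbon. After aqueous work-up this gives (4R)-2-butanoyl-6-{[2,6-bis(butanoyloxy)-3-hexanoyl-4-methoxyphenyl]methyl}-3,5-dihydroxy-4-methyl-4-(3-methylbut-2-en-1-yl)cyclohexa-2,5-dien-1-one F6. K2CO3 in MeOH at 0 °C should then cleave only the two aryl esters and return the route at 25.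

**Further compounds**

F1 | step 9 | rac-2-({2,6-bis[(tert-butyldimethylsilyl)oxy]-3-hexanoyl-4-methoxyphenyl}methyl)-3,5-diethoxy-6-methyl-6-(3-methylbut-2-en-1-yl)cyclohexa-2,4-dien-1-one | CCCCCC(=O)c1c(OC)cc(O[Si](C)(C)C(C)(C)C)c(CC2=C(OCC)C=C(OCC)C(C)(CC=C(C)C)C2=O)c1O[Si](C)(C)C(C)(C)C
F2 | step 9 | rac-2-({2,6-bis[(tert-butyldimethylsilyl)oxy]-3-hexanoyl-4-methoxyphenyl}methyl)-3,5-dihydroxy-4-methyl-4-(3-methylbut-2-en-1-yl)cyclohexa-2,5-dien-1-one | CCCCCC(=O)c1c(OC)cc(O[Si](C)(C)C(C)(C)C)c(CC2=C(O)C(C)(CC=C(C)C)C(O)=CC2=O)c1O[Si](C)(C)C(C)(C)C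
F3 | step 5 | [(3-hexanoyl-2,6-dihydroxy-4-methoxyphenyl)methyl]trimethylammonium iodide | CCCCCC(=O)c1c(OC)cc(O)c(C[N+](C)(C)C)c1O.[I-]
F4 | step 5 | dilithium bisphenoxide of 1-[3-(3-ethoxyprop-2-yn-1-yl)-2,4-dihydroxy-6-methoxyphenyl]hexan-1-one | CCCCCC(=O)c1c(OC)cc([O-])c(CC#COCC)c1[O-].[Li+].[Li+]
F5 | step 10 | (4S)-2-[(3-hexanoyl-2,6-dihydroxy-4-methoxyphenyl)methyl]-3,5-dihydroxy-4-methyl-4-(3-methylbut-2-en-1-yl)cyclohexa-2,5-dien-1-one | CCCCCC(=O)c1c(OC)cc(O)c(CC2=C(O)[C@@](C)(CC=C(C)C)C(O)=CC2=O)c1O
F6 | step 10 | (4R)-2-butanoyl-6-{[2,6-bis(butanoyloxy)-3-hexanoyl-4-methoxyphenyl]methyl}-3,5-dihydroxy-4-methyl-4-(3-methylbut-2-en-1-yl)cyclohexa-2,5-dien-1-one | CCCCCC(=O)c1c(OC)cc(OC(=O)CCC)c(CC2=C(O)[C@@](C)(CC=C(C)C)C(O)=C(C(=O)CCC)C2=O)c1OC(=O)CCC
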